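Ring B (b1–b6, b1 bonded to ring A) is a 4-arylphenol with its allyl group at b5, ortho to the hydroxyl at b4, which is the oxidation pattern of a 2-allyl-4-arylcyclohex-2-enone. Ring B is therefore not coupled to ring A but grown on it: an enamine Robinson annulation joins b1–b2 (Michael addition) and b5–b6 (aldol condensation) in one operation, placing the oxygen and the allyl group in their final positions, and a late dehydrogenation aromatizes the ring. The annulation precursor is the ring A acetaldehyde that already bears the para allyl group and the tertiary terpenyl ether, made by SNAr on an ortho-fluorobenzaldehyde, with the side-chain carbinol masked as a triethylsilyl ether; its partner is hepta-1,6-dien-3-one.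

Key step: step 13

Remark (assumption): commercial (+)-dihydrocarvone, the conjugate-reduction product of (R)-carvone sold as a mixture of C2 epimers, is taken as the chiral starting material; both epimers converge in step 1.
Abbreviation: TerpO = [(2R,4aS,7R,8aS)-2,4a-dimethyl-7-{2-[(triethylsilyl)oxy]propan-2-yl}decahydronaphthalen-2-yl]oxy, the ether residue of alcohol 12.

Step 1
Reactants: 1 (+)-dihydrocarvone; 2 (R)-1-phenylethylamine; 3 but-3-en-2-one
Product: 6 (2S,5R)-2-methyl-2-(3-oxobutyl)-5-(prop-1-en-2-yl)cyclohexan-1-one, via imine 4 (not isolated), via Michael-adduct imine 5 (not isolated)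
Conditions: 2 (1.05 equiv), toluene, reflux, Dean–Stark; then 3 (1.3 equiv), THF, 40 °C; then 10% aq. AcOH, rt
Reagents that add atoms: water, O
Why: Chiral-imine asymmetric Michael addition: the imine reacts through its more substituted secondary enamine tautomer in a cyclic aza-ene-like transition state, and the (R)-phenylethyl group should steer but-3-en-2-one to the C2 face that leaves the methyl group cis to the isopropenyl group (2S), overriding the substrate's own axial-attack preference, which a plain base-mediated annulation would follow to the C2 epimer.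

Step 2
Reactants: 6 (2S,5R)-2-methyl-2-(3-oxobutyl)-5-(prop-1-en-2-yl)cyclohexan-1-one
Product: 8 (4aS,7R)-4a-methyl-7-(prop-1-en-2-yl)-4,4a,5,6,7,8-hexahydronaphthalen-2(3H)-one, via ketol 7 (not isolated)
Conditions: NaOMe, MeOH, rt to 60 °C
Reagents that add atoms: none
Why: Intramolecular aldol condensation (second stage of the Robinson annulation): the methyl ketone enolate adds to the ring carbonyl and ketol 7 loses water by E1cB, while neither existing stereocentre is enolisable.

Step 3
Reactants: 8 (4aS,7R)-4a-methyl-7-(prop-1-en-2-yl)-4,4a,5,6,7,8-hexahydronaphthalen-2(3H)-one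
Product: 9 (4aS,7R,8aS)-4a-methyl-7-(prop-1-en-2-yl)octahydronaphthalen-2(1H)-one (trans-fused)
Conditions: Li, liq. NH3, THF, t-BuOH (1 equiv), −78 °C; then NH4Cl
Reagents that add atoms: none
Why: Dissolving-metal (Birch-type) enone reduction: the β-carbon (C8a) of the reduced enone is protonated axially so that the ring fusion becomes trans to the angular methyl group (8aS), and the isolated isopropenyl alkene is not reduced.

Step 4
Reactants: 9 (4aS,7R,8aS)-4a-methyl-7-(prop-1-en-2-yl)octahydronaphthalen-2(1H)-one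
Product: 10 (4aS,7R,8aS)-7-(2-hydroxypropan-2-yl)-4a-methyloctahydronaphthalen-2(1H)-one
Conditions: Co(acac)2 (20 mol %), PhSiH3, O2 (1 atm), THF, rt
Reagents that add atoms: dioxygen, O=O
Why: Mukaiyama hydration: hydrogen-atom transfer from a cobalt hydride to the 1,1-disubstituted alkene gives the tertiary radical, which is trapped by O2 and reduced to the Markovnikov tertiary alcohol; the saturated ketone is a spectator and no stereocentre is formed.

Step 5
Reactants: 10 (4aS,7R,8aS)-7-(2-hydroxypropan-2-yl)-4a-methyloctahydronaphthalen-2(1H)-one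
Product: 11 (4aS,7R,8aS)-4a-methyl-7-{2-[(triethylsilyl)oxy]propan-2-yl}octahydronaphthalen-2(1H)-one
Conditions: Et3SiOTf, 2,6-lutidine, CH2Cl2, −78 to 0 °C
Reagents that add atoms: triethylsilyl trifluoromethanesulfonate, CC[Si](CC)(CC)OS(=O)(=O)C(F)(F)F
Why: Silylation of the tertiary alcohol with a silyl triflate and a hindered pyridine base, conditions under which the ketone should not be converted to a silyl enol ether at low temperature.

Step 6
Reactants: 11 (4aS,7R,8aS)-4a-methyl-7-{2-[(triethylsilyl)oxy]propan-2-yl}octahydronaphthalen-2(1H)-one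
Product: 12 (2R,4aS,7R,8aS)-2,4a-dimethyl-7-{2-[(triethylsilyl)oxy]propan-2-yl}decahydronaphthalen-2-ol (axial hydroxyl, equatorial methyl)
Conditions: MeTi(OiPr)3 (2 equiv, from MeLi and ClTi(OiPr)3), Et2O, −30 °C to rt; then aq. NH4Cl
Reagents that add atoms: methyllithium, [Li]C (transmetallated in the flask to methyltitanium triisopropoxide, C[Ti](OC(C)C)(OC(C)C)OC(C)C)
Why: Organotitanium 1,2-addition: the bulky methyltitanium reagent should approach the cyclohexanone carbonyl from the equatorial direction (steric approach control, away from the axial hydrogens at C4 and C8a), placing the methyl group equatorial and the hydroxyl axial, which is the 2R configuration.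

Step 7
Reactants: 12 (2R,4aS,7R,8aS)-2,4a-dimethyl-7-{2-[(triethylsilyl)oxy]propan-2-yl}decahydronaphthalen-2-ol; 13 5-bromo-2-fluorobenzaldehyde
Product: 14 5-bromo-2-(TerpO)benzaldehyde
Conditions: KH, 18-crown-6, THF, 0 °C to rt; then 13, 0 °C to rt
Reagents that add atoms: none
Why: Nucleophilic aromatic substitution (addition–elimination): the potassium tertiary alkoxide displaces the fluoride activated by the ortho formyl group, the meta bromide is not activated and stays, and C2 keeps its 2R configuration because its C–O bond is not broken.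

Step 8
Reactants: 14 5-bromo-2-(TerpO)benzaldehyde
Product: 15 5-allyl-2-(TerpO)benzaldehyde
Conditions: CH2=CHCH2SnBu3, Pd(PPh3)4 (5 mol %), toluene, 100 °C
Reagents that add atoms: allyltributylstannane, C=CC[Sn](CCCC)(CCCC)CCCC
Why: Stille cross-coupling: oxidative addition of zerovalent palladium into the aryl bromide, allyl transfer from tin and reductive elimination give the allylarene, with the aldehyde, the silyl ether and the aryl ether untouched.

Step 9
Reactants: 15 5-allyl-2-(TerpO)benzaldehyde
Product: 16 4-allyl-2-(2-methoxyethenyl)-1-(TerpO)benzene (E/Z mixture)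
Conditions: MeOCH2PPh3Cl, NaN(SiMe3)2, THF, 0 °C; then 15, −78 to 0 °C
Reagents that add atoms: (methoxymethyl)triphenylphosphonium chloride, COC[P+](c1ccccc1)(c1ccccc1)c1ccccc1.[Cl-]
Why: Wittig olefination with the methoxymethylene ylide gives the enol ether as an E/Z mixture, both isomers serving equally, and the amide base is too weak to deprotonate the allylarene.

Step 10
Reactants: 16 4-allyl-2-(2-methoxyethenyl)-1-(TerpO)benzene
Product: 17 2-[5-allyl-2-(TerpO)phenyl]acetaldehyde
Conditions: 2 M aq. HCl, THF (1:4), rt; aq. NaHCO3; crude product used at once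
Reagents that add atoms: water, O
Why: Acid-catalysed enol ether hydrolysis (C-protonation, hydration, loss of methanol) unveils the homologous aldehyde; brief exposure to dilute aqueous acid should leave the tertiary alkyl aryl ether and the tertiary silyl ether intact, and the aldehyde is not stored because arylacetaldehydes self-condense.

Step 11
Reactants: 18 pent-4-enoic acid
Product: 20 N-methoxy-N-methylpent-4-enamide, via acyl imidazole 19 (not isolated)
Conditions: 1,1'-carbonyldiimidazole, CH2Cl2, rt; then MeNH(OMe)·HCl, rt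
Reagents that add atoms: N,O-dimethylhydroxylamine hydrochloride, CNOC.Cl
Why: Weinreb amide formation by acyl substitution through acyl imidazole 19.

Step 12
Reactants: 20 N-methoxy-N-methylpent-4-enamide
Product: 21 hepta-1,6-dien-3-one
Conditions: CH2=CHMgBr, THF, 0 °C; poured into cold 1 M HCl
Reagents that add atoms: vinylmagnesium bromide, C=C[Mg]Br
Why: Weinreb ketone synthesis: the chelated tetrahedral adduct prevents over-addition, and the inverse acidic quench protonates the released hydroxylamine before it can add to the new enone.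

Step 13
Reactants: 17 2-[5-allyl-2-(TerpO)phenyl]acetaldehyde; 21 hepta-1,6-dien-3-one
Product: 25 2-allyl-4-[5-allyl-2-(TerpO)phenyl]cyclohex-2-en-1-one (both epimers at the aryl-bearing carbon), via enamine 22 (not isolated), via adduct enamine 23 (not isolated), via keto aldehyde 24 (not isolated)
Conditions: pyrrolidine (1.2 equiv), 4 Å MS, toluene, 0 °C to rt, excess amine evaporated; then 21 (1.1 equiv), toluene, 0 °C to rt; then AcOH, NaOAc, H2O, 70 °C
Reagents that add atoms: none
Why: Stork enamine variant of the Robinson annulation: the β-carbon of enamine 22 (b1) adds to the unsubstituted vinyl terminus of 21 to form b1–b2, buffered hydrolysis of adduct 23 releases keto aldehyde 24, and the ketone α′-methylene (b5) then attacks the aldehyde carbon (b6) under pyrrolidinium acetate catalysis, the ketol losing water by E1cB to the conjugated enone. The closest known reaction type is the annulation of aldehyde enamines, arylacetaldehyde enamines included, with alkyl vinyl ketones to 4-substituted cyclohex-2-enones. Ring B closes by a 6-(enolendo)-exo-trig aldol addition. The only new stereocentre, b1, forms without control as both epimers, which is harmless because it becomes an aromatic carbon two steps later. The step needs mono-addition and a single aldol regiochemistry: removal of free pyrrolidine and a near-stoichiometric charge of 21 should limit a second Michael addition, and only the α′-methylene can close a six-membered ring (the alternatives would be four-membered), which fixes the allyl group on b5. The weakly acidic buffer should leave the allyl alkene unconjugated, since its CH2 on the enone α-carbon is not enolisable, and should spare the silyl ether and the tertiary aryl ether.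

Step 14
Reactants: 25 2-allyl-4-[5-allyl-2-(TerpO)phenyl]cyclohex-2-en-1-one
Product: 26 {[6-allyl-4-(5-allyl-2-(TerpO)phenyl)cyclohexa-1,5-dien-1-yl]oxy}trimethylsilane
Conditions: LiN(i-Pr)2 (LDA), THF, −78 °C; then Me3SiCl, −78 to 0 °C; pentane, filtration
Reagents that add atoms: chlorotrimethylsilane, C[Si](C)(C)Cl
Why: Kinetic enolisation and O-silylation (silyl dienol ether formation): the hindered amide should remove an α′ hydrogen at b3, not the γ hydrogen at b1, giving the cross-conjugated 2-silyloxydiene that directs the coming palladation to b3 and away from the allyl-bearing b5.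

Step 15
Reactants: 26 {[6-allyl-4-(5-allyl-2-(TerpO)phenyl)cyclohexa-1,5-dien-1-yl]oxy}trimethylsilane
Product: 28 2-allyl-4-[5-allyl-2-(TerpO)phenyl]phenol, via dienone 27 (not isolated)
Conditions: Pd(OAc)2 (1.0 equiv), MeCN, rt
Reagents that add atoms: none
Why: Saegusa–Ito oxidation: the b3-palladated ketone undergoes β-hydride elimination towards b2 to give dienone 27, which tautomerises spontaneously to the phenol and so erases the b1 stereocentre; one equivalent of Pd(OAc)2 without re-oxidant limits contact of divalent palladium with the allyl groups.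

Step 16
Reactants: 28 2-allyl-4-[5-allyl-2-(TerpO)phenyl]phenol
Product: 29 2-allyl-4-[5-allyl-2-{[(2R,4aS,7R,8aS)-7-(2-hydroxypropan-2-yl)-2,4a-dimethyldecahydronaphthalen-2-yl]oxy}phenyl]phenol (CNP0342687.1)
Conditions: Bu4NF, THF, rt to 40 °C; aq. NH4Cl
Reagents that add atoms: none
Why: Fluoride-induced cleavage of the tertiary silyl ether (desilylation driven by the Si–F bond) under non-acidic conditions that spare the tertiary alkyl aryl ether and the allyl groups.

Compound list
1 | (+)-dihydrocarvone, (2R,5R)-2-methyl-5-(prop-1-en-2-yl)cyclohexan-1-one (commercial material contains the 2S epimer) | CC(=C)[C@@H]1CC[C@@H](C)C(=O)C1 | starting material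
2 | (R)-1-phenylethylamine (chiral auxiliary) | C[C@@H](N)c1ccccc1 | starting material
3 | but-3-en-2-one | CC(=O)C=C | starting material
4 | (1R)-N-[(5R)-2-methyl-5-(prop-1-en-2-yl)cyclohexylidene]-1-phenylethan-1-amine (C2 epimers, in equilibrium with the secondary enamine) | CC(=C)[C@@H]1CCC(C)C(=N[C@H](C)c2ccccc2)C1 | intermediate (not isolated)
5 | 4-[(1S,4R)-1-methyl-2-{[(1R)-1-phenylethyl]imino}-4-(prop-1-en-2-yl)cyclohexyl]butan-2-one | CC(=C)[C@@H]1CC[C@@](C)(CCC(C)=O)C(=N[C@H](C)c2ccccc2)C1 | intermediate (not isolated)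
6 | (2S,5R)-2-methyl-2-(3-oxobutyl)-5-(prop-1-en-2-yl)cyclohexan-1-one | CC(=C)[C@@H]1CC[C@@](C)(CCC(C)=O)C(=O)C1 | intermediate
7 | (4aS,7R)-8a-hydroxy-4a-methyl-7-(prop-1-en-2-yl)octahydronaphthalen-2(1H)-one (configuration at C8a not defined) | CC(=C)[C@@H]1CC[C@@]2(C)CCC(=O)CC2(O)C1 | intermediate (not isolated)
8 | (4aS,7R)-4a-methyl-7-(prop-1-en-2-yl)-4,4a,5,6,7,8-hexahydronaphthalen-2(3H)-one | CC(=C)[C@@H]1CC[C@@]2(C)CCC(=O)C=C2C1 | intermediate
9 | (4aS,7R,8aS)-4a-methyl-7-(prop-1-en-2-yl)octahydronaphthalen-2(1H)-one | O=C1CC[C@]2(C)CC[C@@H](C(C)=C)C[C@H]2C1 | intermediate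
10 | (4aS,7R,8aS)-7-(2-hydroxypropan-2-yl)-4a-methyloctahydronaphthalen-2(1H)-one | O=C1CC[C@]2(C)CC[C@@H](C(C)(C)O)C[C@H]2C1 | intermediate
11 | (4aS,7R,8aS)-4a-methyl-7-{2-[(triethylsilyl)oxy]propan-2-yl}octahydronaphthalen-2(1H)-one | O=C1CC[C@]2(C)CC[C@@H](C(C)(C)O[Si](CC)(CC)CC)C[C@H]2C1 | intermediate
12 | (2R,4aS,7R,8aS)-2,4a-dimethyl-7-{2-[(triethylsilyl)oxy]propan-2-yl}decahydronaphthalen-2-ol | O[C@]1(C)CC[C@]2(C)CC[C@@H](C(C)(C)O[Si](CC)(CC)CC)C[C@H]2C1 | intermediate
13 | 5-bromo-2-fluorobenzaldehyde | O=Cc1cc(Br)ccc1F | starting material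
14 | 5-bromo-2-(TerpO)benzaldehyde | O=Cc1cc(Br)ccc1O[C@]2(C)CC[C@]3(C)CC[C@@H](C(C)(C)O[Si](CC)(CC)CC)C[C@H]3C2 | intermediate
15 | 5-allyl-2-(TerpO)benzaldehyde | O=Cc1cc(CC=C)ccc1O[C@]2(C)CC[C@]3(C)CC[C@@H](C(C)(C)O[Si](CC)(CC)CC)C[C@H]3C2 | intermediate
16 | 4-allyl-2-(2-methoxyethenyl)-1-(TerpO)benzene (E/Z mixture) | COC=Cc1cc(CC=C)ccc1O[C@]2(C)CC[C@]3(C)CC[C@@H](C(C)(C)O[Si](CC)(CC)CC)C[C@H]3C2 | intermediate
17 | 2-[5-allyl-2-(TerpO)phenyl]acetaldehyde | O=CCc1cc(CC=C)ccc1O[C@]2(C)CC[C@]3(C)CC[C@@H](C(C)(C)O[Si](CC)(CC)CC)C[C@H]3C2 | intermediate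
18 | pent-4-enoic acid | C=CCCC(=O)O | starting material
19 | 1-(1H-imidazol-1-yl)pent-4-en-1-one | C=CCCC(=O)n1ccnc1 | intermediate (not isolated)
20 | N-methoxy-N-methylpent-4-enamide | C=CCCC(=O)N(C)OC | intermediate
21 | hepta-1,6-dien-3-one | C=CC(=O)CCC=C | intermediate
22 | 1-{(E)-2-[5-allyl-2-(TerpO)phenyl]ethenyl}pyrrolidine | C1CCN(C1)/C=C/c1cc(CC=C)ccc1O[C@]2(C)CC[C@]3(C)CC[C@@H](C(C)(C)O[Si](CC)(CC)CC)C[C@H]3C2 | intermediate (not isolated)
23 | 1-{2-[5-allyl-2-(TerpO)phenyl]-5-oxonona-1,8-dien-1-yl}pyrrolidine (open form of the Michael adduct) | O=C(CCC=C)CCC(=CN1CCCC1)c1cc(CC=C)ccc1O[C@]2(C)CC[C@]3(C)CC[C@@H](C(C)(C)O[Si](CC)(CC)CC)C[C@H]3C2 | intermediate (not isolated)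
24 | 2-[5-allyl-2-(TerpO)phenyl]-5-oxonon-8-enal (both epimers at C2) | O=CC(CCC(=O)CCC=C)c1cc(CC=C)ccc1O[C@]2(C)CC[C@]3(C)CC[C@@H](C(C)(C)O[Si](CC)(CC)CC)C[C@H]3C2 | intermediate (not isolated)
25 | 2-allyl-4-[5-allyl-2-(TerpO)phenyl]cyclohex-2-en-1-one (both epimers at C4) | O=C1CCC(c2cc(CC=C)ccc2O[C@]3(C)CC[C@]4(C)CC[C@@H](C(C)(C)O[Si](CC)(CC)CC)C[C@H]4C3)C=C1CC=C | intermediate
26 | {[6-allyl-4-(5-allyl-2-(TerpO)phenyl)cyclohexa-1,5-dien-1-yl]oxy}trimethylsilane (both epimers at C4) | C[Si](C)(C)OC1=CCC(c2cc(CC=C)ccc2O[C@]3(C)CC[C@]4(C)CC[C@@H](C(C)(C)O[Si](CC)(CC)CC)C[C@H]4C3)C=C1CC=C | intermediate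
27 | 2-allyl-4-[5-allyl-2-(TerpO)phenyl]cyclohexa-2,5-dien-1-one | O=C1C=CC(c2cc(CC=C)ccc2O[C@]3(C)CC[C@]4(C)CC[C@@H](C(C)(C)O[Si](CC)(CC)CC)C[C@H]4C3)C=C1CC=C | intermediate (not isolated)
28 | 2-allyl-4-[5-allyl-2-(TerpO)phenyl]phenol | C=CCc1ccc(O[C@]2(C)CC[C@]3(C)CC[C@@H](C(C)(C)O[Si](CC)(CC)CC)C[C@H]3C2)c(-c2ccc(O)c(CC=C)c2)c1 | intermediate
29 | 2-allyl-4-[5-allyl-2-{[(2R,4aS,7R,8aS)-7-(2-hydroxypropan-2-yl)-2,4a-dimethyldecahydronaphthalen-2-yl]oxy}phenyl]phenol | C=CCc1ccc(O[C@]2(C)CC[C@]3(C)CC[C@@H](C(C)(C)O)C[C@H]3C2)c(-c2ccc(O)c(CC=C)c2)c1 | target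

Total step count: 16. Longest linear sequence: 14 steps (steps 1–10 and 13–16, from 1 to 29); the two-step branch to 21 (steps 11 and 12) joins at step 13.

Steps most likely to fail

Step 13 (annulation). A second Michael addition of the adduct enamine to the vinyl ketone, oligomerisation of the vinyl ketone, or stalling at the open keto aldehyde would erode the ring closure. The fallback attaches ring B ready-made by biaryl coupling instead of growing it. It sets out from aldehyde 15: Baeyer–Villiger oxidation (mCPBA, NaHCO3, CH2Cl2, 0 °C; the electron-rich aryl group migrates) should give 5-allyl-2-(TerpO)phenyl formate F1, methanolysis (K2CO3, MeOH) should give 5-allyl-2-(TerpO)phenol F2, and Tf2O with pyridine should give 5-allyl-2-(TerpO)phenyl trifluoromethanesulfonate F3. Suzuki–Miyaura coupling (Pd(OAc)2, SPhos, K3PO4, toluene/H2O, 80 °C) with 2-allyl-4-(4,4,5,5-tetramethyl-1,3,2-dioxaborolan-2-yl)phenol F4, itself prepared from 2-allyl-4-bromophenol by Miyaura borylation (B2pin2, Pd(dppf)Cl2, KOAc), would then deliver 28, where the route is rejoined before the final desilylation.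

Step 7 (aryl ether formation). Reversible addition of the hindered tertiary alkoxide to the formyl group, followed by hydride transfer between aldehyde molecules, may outrun substitution at the fluorine-bearing carbon. The fallback starts again from alcohol 12 and changes the activating group: the potassium alkoxide (KH, 18-crown-6, THF) is arylated with 5-bromo-2-fluorobenzonitrile, whose nitrile activates the fluoride comparably but is neither attacked reversibly nor a hydride acceptor, and can be heated, to give 5-bromo-2-(TerpO)benzonitrile F5. Partial reduction with i-Bu2AlH (toluene, −78 °C) and hydrolysis of the aldimine on aqueous work-up would return the route to aldehyde 14.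

Step 15 (dehydrogenation). Divalent palladium may engage the newly formed 2-allylphenol in an oxidative cyclisation towards a benzofuran, or a palladium hydride may move the terminal alkenes into conjugation. The fallback is a metal-free dehydrogenation through a selenoxide that bypasses 26. It sets out from enone 25: the kinetic lithium enolate (LiN(i-Pr)2, THF, −78 °C) is trapped with PhSeCl to give 2-allyl-4-[5-allyl-2-(TerpO)phenyl]-6-(phenylselanyl)cyclohex-2-en-1-one F6. Oxidation at selenium (mCPBA, one equivalent, CH2Cl2, −78 °C, then i-Pr2NH and warming) should trigger syn-elimination to dienone 27, which tautomerises to 28.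

Further compounds
F1 | step 13 | 5-allyl-2-(TerpO)phenyl formate | O=COc1cc(CC=C)ccc1O[C@]2(C)CC[C@]3(C)CC[C@@H](C(C)(C)O[Si](CC)(CC)CC)C[C@H]3C2
F2 | step 13 | 5-allyl-2-(TerpO)phenol | Oc1cc(CC=C)ccc1O[C@]2(C)CC[C@]3(C)CC[C@@H](C(C)(C)O[Si](CC)(CC)CC)C[C@H]3C2
F3 | step 13 | 5-allyl-2-(TerpO)phenyl trifluoromethanesulfonate | O=S(=O)(Oc1cc(CC=C)ccc1O[C@]2(C)CC[C@]3(C)CC[C@@H](C(C)(C)O[Si](CC)(CC)CC)C[C@H]3C2)C(F)(F)F
F4 | step 13 | 2-allyl-4-(4,4,5,5-tetramethyl-1,3,2-dioxaborolan-2-yl)phenol | C=CCc1cc(ccc1O)B1OC(C)(C)C(C)(C)O1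
F5 | step 7 | 5-bromo-2-(TerpO)benzonitrile | N#Cc1cc(Br)ccc1O[C@]2(C)CC[C@]3(C)CC[C@@H](C(C)(C)O[Si](CC)(CC)CC)C[C@H]3C2
F6 | step 15 | 2-allyl-4-[5-allyl-2-(TerpO)phenyl]-6-(phenylselanyl)cyclohex-2-en-1-one | O=C1C([Se]c2ccccc2)CC(c2cc(CC=C)ccc2O[C@]3(C)CC[C@]4(C)CC[C@@H](C(C)(C)O[Si](CC)(CC)CC)C[C@H]4C3)C=C1CC=C
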